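Readings and results are calculated for substances that don't exist.

A tempting mistake is to read these curves and believe you know which partner sets the pace. The charges are nearly equal, so substrate and reagent fall together.

| setting | winter | dusk | noon | delta | alpha | zeta | eta |
|---|---|---|---|---|---|---|---|
| substrate | 0.050 M | 0.050 M | 0.050 M | 0.050 M | 0.050 M (fed, over 10.0 min) | 0.050 M | 0.050 M |
| reagent | 0.0525 M | 0.0525 M | 0.0525 M | 0.0525 M (fed, over 10.0 min) | 0.0525 M | 0.0525 M | 0.0525 M |
| free catalyst | 1 mM | 1.4 mM | 2.2 mM | 1.0 mM | 1.0 mM | 1.0 mM | 1.0 mM |
| remark | run made earlier | run made earlier | run made earlier | all but reagent at the start; reagent goes in evenly over 10.0 min, the run ends at 10 min | all but substrate at the start; substrate goes in evenly over 10.0 min, the run ends at 10 min | one stirred flow tank at steady state, fed with the mixture as stated, mean residence time 10 min | everything together in a closed stirred flask, run for 10 min |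
| time |  |  |  | 10 min | 10 min |  | 10 min |

| winter: time / min | winter: target / % | dusk: time / min | dusk: target / % | noon: time / min | noon: target / % |
|---|---|---|---|---|---|
| 0.833 | 13.7 | 0.667 | 15.5 | 1.50 | 47.2 |
| 1.50 | 22.4 | 2.00 | 40.4 | 3.00 | 73.5 |
| 2.50 | 37.4 | 3.00 | 54.4 | 5.00 | 88.3 |
| 3.00 | 43.7 | 5.00 | 76.7 | 6.00 | 96.0 |
| 4.00 | 53.5 | 8.00 | 90.2 | 8.00 | 96.0 |
| 5.00 | 62.4 | 10.0 | 92.9 | 10.0 | 98.7 |
| 6.00 | 69.6 | 12.0 | 97.2 | 12.0 | 97.9 |

(standard deviation of a reading: 1 percentage point)

- order of the set-ups by the amount of target at the outlet or at the end, in percent of the substrate put in, highest first (delta / alpha / zeta / eta)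
- amount of target at the outlet or at the end, in percent of the substrate put in, delta
- amount of target at the outlet or at the end, in percent of the substrate put in, alpha
- amount of target at the outlet or at the end, in percent of the substrate put in, zeta
- amount of target at the outlet or at the end, in percent of the substrate put in, eta

**What can you read safely?** The runs are closed flasks, and I read each as a single exponential. In the winter run the last reading gives 0.198 min⁻¹, and the reading at 3.00 min gives 0.191 min⁻¹. I call this the clearing constant k: the pseudo-first-order constant at 1 mM of free catalyst.

**Does it follow the catalyst?** Yes. The noon run gives 0.429 min⁻¹ at 2.2 mM.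

**But first order in which partner?** Take noon at 8.00 min. A curve tied to reagent, with its small excess, predicts 99.5%. One tied to substrate predicts 96.8%. The reading is 96.0%. That is one reading with scatter, so it leans and does not prove. I commit to substrate.

**So what is the rule?** Replace the curve by its mean: target made equals k times mean [substrate] times time.

**Eta?** The mean is the exponential's, which gives 86.3%.

**Zeta?** The tank holds one [substrate], and that level is its mean. This gives 66.5%.

**Alpha?** Substrate goes in evenly over 10.0 min, so it arrives late and the mean is lower. I get 56.5%.

**Delta is the weak spot. Isn't reagent short there?** Early, yes. The feed brings 0.105 min⁻¹ of the substrate charge, slower than the starting demand k. So target follows the feed until k[substrate] falls to it, at 52.9% of the substrate, after 4.48 min. Then substrate decays with k, which gives 82.3%.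

The forecast, holding that “reagent mainly limits”, gave 54% for delta, 75% for alpha, 64% for zeta and 85% for eta, in the order eta > alpha > zeta > delta, which differs from mine for delta and alpha.

The flasks give 80.0% for delta, 60.4% for alpha, 68.7% for zeta and 87.0% for eta, in the order eta > delta > zeta > alpha.

    reagent + free catalyst ⇌ catalyst intermediate A (K = 32.0 M⁻¹, k = 2100 M⁻¹ s⁻¹)
    catalyst intermediate A ⇌ catalyst intermediate B (K = 2.20, k = 110 s⁻¹)
    catalyst intermediate B ⇌ released group + catalyst intermediate C (K = 1.00 M, k = 34.0 s⁻¹)
    substrate + catalyst intermediate C ⇌ catalyst intermediate D (K = 13.0 M⁻¹, k = 220 M⁻¹ s⁻¹)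
    catalyst intermediate D → free catalyst + target (k = 0.380 s⁻¹)
    2 substrate → self-condensation product (k = 0.00110 M⁻¹ s⁻¹)

My order stands, and alpha lies 3.9 percentage points above my figure. In delta at 5.00 min, target stood at 47.4%, substrate at 50.3% and reagent at 3.26% of its own charge. By 10.0 min target had gained 33 points, while k times the mean of the two substrate values over that time gives 33.6%. For eta over the same minutes, k gives 23.4%. Target in eta rose by 25 points.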